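**Retrosynthetic overview**
1. First cut: the aryl–CH2(prenyl) bond. Target ⇒ ortho-bromo aryl ester + prenyl acetate. This bond is made last, at a cathode under nickel catalysis (cross-electrophile coupling).
2. Second cut: the aryl ester C–O bond ⇒ methyl (E)-3-bromo-4-hydroxycinnamate + (S)-3-acetoxybutanoic acid. The acid comes from bought (S)-3-hydroxybutanoic acid, which carries the only stereocentre; its C–O bond is never broken.
3. Third cut: the cinnamate C=C ⇒ 3-bromo-4-hydroxybenzaldehyde + Ph3P=CHCO2Me (E-selective Wittig).
4. No ring is formed. The benzene ring is bought with O and Br already in place, and the final acyl group doubles as the phenol mask, so there are no protecting-group steps.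

Assumption: the stereocentre in the given SMILES is (S), and compound 3 is treated as not stocked and is made in one step.

**Step 1**
Reactants: 1 3-bromo-4-hydroxybenzaldehyde; 2 methyl (triphenyl-λ5-phosphanylidene)acetate
Product: 3 methyl (2E)-3-(3-bromo-4-hydroxyphenyl)prop-2-enoate
Conditions: 2 (1.25 equiv), toluene, 90 °C, 5 h; crystallise or pass through a short silica plug (expected 85–90 %, E:Z > 20:1)
Reagents that add atoms: none
Why: Wittig olefination with an ester-stabilised ylide gives the E-alkene, tolerates the free phenol and the aryl bromide in a non-polar solvent, and creates no stereocentre.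

**Step 2**
Reactants: 4 (3S)-3-hydroxybutanoic acid (1.2 equiv); 3 methyl (2E)-3-(3-bromo-4-hydroxyphenyl)prop-2-enoate
Product: 6 methyl (2E)-3-(3-bromo-4-{[(3S)-3-(acetyloxy)butanoyl]oxy}phenyl)prop-2-enoate, via (3S)-3-(acetyloxy)butanoic acid 5 (not isolated)
Conditions: AcCl (3 equiv), neat, 0 → 23 °C, 2 h; evaporate (toluene chase); then 3, EDC·HCl (1.3 equiv), DMAP (0.1 equiv), CH2Cl2, 0 → 23 °C, 6 h (expected 75–80 %)
Reagents that add atoms: acetyl chloride, CC(=O)Cl
Why: O-acetylation breaks only the O–H bond, so the bought (S) centre is retained, its by-products are all volatile, and the crude acid then undergoes a Steglich-type carbodiimide esterification with catalytic DMAP at 0 °C, mild enough to avoid E1cB loss of acetate.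

**Step 3**
Reactants: 6 methyl (2E)-3-(3-bromo-4-{[(3S)-3-(acetyloxy)butanoyl]oxy}phenyl)prop-2-enoate; 7 prenyl acetate (3-methylbut-2-en-1-yl acetate, 2.0 equiv)
Product: 8 methyl (2E)-3-[4-{[(3S)-3-(acetyloxy)butanoyl]oxy}-3-(3-methylbut-2-en-1-yl)phenyl]prop-2-enoate (target)
Conditions: NiBr2(dme) (10 mol %), 4,4'-di-tert-butyl-2,2'-bipyridine (12 mol %), Bu4NBF4 (0.1 M), dry N,N-dimethylacetamide, undivided cell, Zn anode, Ni-foam cathode, constant current 5 mA (about 2 mA cm-2), 2.3 F/mol, 25 °C, argon, foil-wrapped; aq. NH4Cl work-up (projected 50–65 %)
Reagents that add atoms: none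
Why: Proposed new method: a nickel-electrocatalytic cross-electrophile prenylation of a fully functionalised aryl bromide, in which zerovalent nickel made at the cathode (about −1.2 V vs SCE) inserts into the C–Br bond of 6, the ortho-acyloxy group makes the resulting divalent aryl-nickel bromide too hindered to go on to biaryl, its one-electron reduction (about −1.4 V, still some 0.4 V short of cinnamate reduction) gives a monovalent aryl-nickel that ionises prenyl acetate, and the trivalent aryl(prenyl)nickel reductively eliminates at the unsubstituted CH2 terminus because the alternative would build a quaternary benzylic carbon beside an ortho substituent, so the linear prenyl arene should form; zinc ions from the anode bind the expelled acetate, the medium stays non-basic and light is excluded, so the E-alkene, both esters and the (S) centre are untouched; the closest known reaction type is the nickel-catalysed reductive coupling (zinc powder or electroreductive) of simple aryl halides with allylic acetates, here extended to a 3,3-disubstituted allyl donor on an ortho-acyloxy aryl bromide that also carries a reducible cinnamate and an elimination-prone β-acetoxy ester.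

**Compound list**
1 | 3-bromo-4-hydroxybenzaldehyde | O=Cc1ccc(O)c(Br)c1 | starting material
2 | methyl (triphenyl-λ5-phosphanylidene)acetate | COC(=O)C=P(c1ccccc1)(c1ccccc1)c1ccccc1 | starting material
3 | methyl (2E)-3-(3-bromo-4-hydroxyphenyl)prop-2-enoate | COC(=O)/C=C/c1ccc(O)c(Br)c1 | intermediate
4 | (3S)-3-hydroxybutanoic acid | O=C(O)C[C@H](C)O | starting material
5 | (3S)-3-(acetyloxy)butanoic acid | O=C(O)C[C@H](C)OC(C)=O | intermediate
6 | methyl (2E)-3-(3-bromo-4-{[(3S)-3-(acetyloxy)butanoyl]oxy}phenyl)prop-2-enoate | COC(=O)/C=C/c1ccc(OC(=O)C[C@H](C)OC(C)=O)c(Br)c1 | intermediate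
7 | prenyl acetate (3-methylbut-2-en-1-yl acetate) | CC(C)=CCOC(C)=O | starting material
8 | methyl (2E)-3-[4-{[(3S)-3-(acetyloxy)butanoyl]oxy}-3-(3-methylbut-2-en-1-yl)phenyl]prop-2-enoate | COC(=O)/C=C/c1ccc(OC(=O)C[C@H](C)OC(C)=O)c(CC=C(C)C)c1 | target

**Total step count:** 3 (step 2 is a two-stage, one-flask operation).
**Longest linear sequence:** 3 (1 → 3 → 6 → 8).

**Steps most likely to fail, with fallbacks**

The highest risk is the new electrolysis, step 3. Possible failures:
- hydrodebromination of 6;
- prenyl–prenyl or biaryl homocoupling;
- cathodic hydrodimerisation of the cinnamate if the catalyst starves;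
- some branched isomer.

The fallback drops electrolysis and cross-electrophile logic for a conventional nucleophile/electrophile coupling, which is known chemistry. It sets out from 6. A base-free Migita–Kosugi–Stille reaction with tributyl(3-methylbut-2-en-1-yl)stannane (1.3 equiv) and Pd(PPh3)4 (5 mol %) in toluene at 100 °C gives the linear prenyl arene. It comes back to the route directly at 8. No new compound arises on this path (entry F0).

The second risk is step 2. The acidic, hindered ortho-bromophenol is a poor nucleophile, so N-acylurea can form. DMAP can trigger E1cB to the crotonate. Residual AcCl would give the aryl acetate. The fallback changes from in-flask carbodiimide activation to an isolated acyl chloride used without DMAP. It sets out from 5, this time isolated by evaporation. Oxalyl chloride with catalytic DMF in CH2Cl2 gives (3S)-3-(acetyloxy)butanoyl chloride F1, which is freed of volatiles. F1 is then added to 3 and pyridine (1.5 equiv) in CH2Cl2 at −20 °C. The path comes back at 6.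

The third risk is step 1. The phenol of 1 (pKa near 7) can protonate ylide 2, leaving a deactivated phenolate aldehyde and stalling the reaction. The fallback reverses the order of events, so the phenol is already masked by the acyl group it must carry in the end. It sets out from 1, which is esterified with crude 5 (EDC·HCl, catalytic DMAP, CH2Cl2, 0 °C) to give 2-bromo-4-formylphenyl (3S)-3-(acetyloxy)butanoate F2. This activated aldehyde then undergoes the Wittig reaction with 2 in CH2Cl2 at 23 °C. The path bypasses 3 and comes back at 6 with the same step count.

**Further compounds**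
F0 | step 3 | none | none
F1 | step 2 | (3S)-3-(acetyloxy)butanoyl chloride | O=C(Cl)C[C@H](C)OC(C)=O
F2 | step 1 | 2-bromo-4-formylphenyl (3S)-3-(acetyloxy)butanoate | O=Cc1ccc(OC(=O)C[C@H](C)OC(C)=O)c(Br)c1
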